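**Retrosynthetic overview**
1. Target ⇐ γ-lactonisation of a spiro-THF hydroxy acid ⇐ 5-exo opening of a C13 epoxide by the 9-OH (inversion at C13) ⇐ addition of a malic-acid-derived C11–C16 alkylcerium (fragment 2) to tricyclic ketone 16 (fragment 1).
2. 16 ⇐ hydrogenation and δ-lactonisation of enone 14 ⇐ γ-hydroxylation of the dienolate produced by the key intramolecular 1,6-Michael addition that closes ring A onto dienone 10.
3. 10 ⇐ (S)-carvone by two α′-alkylations (C1–C4/C19 chain, then C20) and dealkenylation of the isopropenyl group.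
4. Ring order: ring B (carvone) → ring A (Michael) → δ-lactone → tetrahydrofuran → γ-lactone.

Assumption: the SMILES is taken literally, (4S,5S,6R,8R,9R,10S,13R); on ring B, C20, H5, 6-OH, H8 and C11 lie on one face (β) and C1, C4, 8-CH3 and O9 on the other (α), so rings A and B are cis-fused.
Numbering (labdane): ring B = C5–C10; ring A = C1–C5 and C10; C17 = CH3 on C8; C18 = CH3 on C4; C19 = C=O on C4; C20 = CH2 on C10; side chain C11–C16 (C13 spiro, C16 = γ-lactone C=O).

**Route**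

Step 1
Reactants: 1 benzyl propanoate
Product: 3 benzyl 5-iodo-2-methylpentanoate (racemic), via lithium enolate 2 (not isolated)
Conditions: LiN(i-Pr)2, THF, −78 °C; I(CH2)3I (3 equiv), DMPU, −78 to −20 °C
Reagents that add atoms: 1,3-diiodopropane, ICCCI
Why: Ester enolate SN2 alkylation, with excess diiodide suppressing double alkylation; the new stereocentre is erased later because it becomes the enolate carbon of step 5.

Step 2
Reactants: 4 (S)-(+)-carvone; 3 benzyl 5-iodo-2-methylpentanoate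
Product: 6 benzyl 2-methyl-5-[(1R,6S)-3-methyl-2-oxo-6-(prop-1-en-2-yl)cyclohex-3-en-1-yl]pentanoate, via carvone lithium enolate 5 (not isolated)
Conditions: LiN(i-Pr)2, THF, −78 °C; then 3, DMPU, −78 to −20 °C
Reagents that add atoms: none
Why: Kinetic α′-enolate SN2 alkylation of carvone goes mainly anti to the isopropenyl group; this centre is re-enolised in step 3, so only its constitution matters.

Step 3
Reactants: 6 monoalkylated carvone
Product: 8 benzyl 5-[(1S,6R)-1-(benzyloxymethyl)-3-methyl-2-oxo-6-(prop-1-en-2-yl)cyclohex-3-en-1-yl]-2-methylpentanoate, via lithium enolate 7 (not isolated)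
Conditions: LiN(i-Pr)2, THF, −78 °C; BnOCH2Cl, −78 to −40 °C
Reagents that add atoms: benzyl chloromethyl ether, ClCOCc1ccccc1
Why: Enolate C-alkylation creates the C10 quaternary centre; the electrophile enters anti to the pseudo-axial isopropenyl group (A1,2 strain), so CH2OBn is trans and the ester chain cis to it, which fixes C10 as S.

Step 4
Reactants: 8 dialkylated carvone
Product: 10 benzyl 5-[(1S)-1-(benzyloxymethyl)-3-methyl-2-oxocyclohexa-3,5-dien-1-yl]-2-methylpentanoate, via methoxy hydroperoxide 9 (not isolated)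
Conditions: O3, MeOH/CH2Cl2, −78 °C; then Cu(OAc)2·H2O, FeSO4·7H2O, −20 °C to rt
Reagents that add atoms: none
Why: Chemoselective ozonolysis of the electron-rich isopropenyl group gives the methoxy hydroperoxide, and iron-induced alkoxy-radical β-scission followed by Cu(OAc)2 oxidation (dealkenylative fragmentation) installs C5=C6; C10 is now the only ring stereocentre.

Step 5
Reactants: 10 cyclohexa-2,4-dienone
Product: 13 cis-fused silyl dienol ether (9-OTBS and C6=C7 and C8=C9 diene; 5β-H; 4α-CH3; 4β-CO2Bn; 10β-CH2OBn), via potassium ester enolate 11 (not isolated), via potassium dienolate 12 (not isolated)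
Conditions: KN(SiMe3)2, 18-crown-6, THF, −78 to −40 °C; then TBSCl, −78 to 0 °C
Reagents that add atoms: tert-butyldimethylsilyl chloride, CC(C)(C)[Si](C)(C)Cl
Why: Key ring closure by intramolecular vinylogous (1,6) Michael addition: the ester enolate (the only acidic site of the non-enolisable dienone) attacks C5 from the face of its tether to give cis-fused ring A (H5 cis to C20), with the bulky enolate group equatorial in the chair-like transition state so that C19 ends cis to C20 (4S), and the dienolate is trapped on oxygen.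

Step 6
Reactants: 13 silyl dienol ether
Product: 14 benzyl ester of the (4S,5S,6R,10S)-6β-hydroxy-9-oxo-7-ene bicyclic acid (10β-CH2OBn)
Conditions: DMDO, acetone/CH2Cl2, −78 °C; then AcOH, THF/H2O, 0 °C
Reagents that add atoms: dimethyldioxirane, CC1(C)OO1
Why: Vinylogous Rubottom oxidation: the dioxirane attacks the terminal C6=C7 bond on the convex β face (anti to ring A at C5), giving the 6β-alcohol and restoring the enone.

Step 7
Reactants: 14 hydroxy enone
Product: 16 (4S,5S,6R,8R,10S)-6β-hydroxy-8α-methyl-9-oxo cis-decalin 19,20-lactone, via hydroxy acid 15 (not isolated)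
Conditions: H2 (1 atm), Pd/C, EtOAc, rt; filter; PPTS (cat.), PhMe, 50 °C
Reagents that add atoms: none
Why: Hydrogenolysis of both benzyl groups and hydrogenation of the enone from the convex β face (8α-CH3) are followed by mild acid-catalysed lactonisation of the 1,3-diaxial C19 acid and C20 alcohol; the 6-OH is trans to C19 across C4–C5 and cannot lactonise, and the conditions are too mild to epimerise C8.

Step 8
Reactants: 17 (S)-malic acid
Product: 18 [(2S,4S)-2-tert-butyl-5-oxo-1,3-dioxolan-4-yl]acetic acid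
Conditions: t-BuCHO, TsOH (cat.), H2SO4 (cat.), pentane, reflux (Dean–Stark)
Reagents that add atoms: pivalaldehyde, CC(C)(C)C=O
Why: Acetalisation of the α-hydroxy acid unit gives the cis dioxolanone (Seebach acetal), which stores the chirality of the future C13 in the acetal centre.

Step 9
Reactants: 18 dioxolanone acid
Product: 20 [(2S,4S)-2-tert-butyl-5-oxo-4-(prop-2-en-1-yl)-1,3-dioxolan-4-yl]acetic acid, via dilithium dianion 19 (not isolated)
Conditions: LiN(SiMe3)2 (2.2 equiv), THF, −78 °C; allyl bromide, −78 to −20 °C; aq. HCl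
Reagents that add atoms: allyl bromide, C=CCBr
Why: Self-regeneration of the stereocentre: the enolate is allylated anti to the tert-butyl group, so allyl replaces H with retention and the future C13 becomes quaternary.

Step 10
Reactants: 20 allylated dioxolanone acid
Product: 21 (3S)-3-(hydroxymethyl)hex-5-ene-1,3-diol
Conditions: LiAlH4, THF, 0 °C to reflux
Reagents that add atoms: none
Why: Hydride reduction of the dioxolanone carbonyl, the released pivalaldehyde and the carboxylic acid gives the triol without touching the quaternary centre or the alkene.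

Step 11
Reactants: 21 triol
Product: 22 2-[(4S)-2,2-dimethyl-4-(prop-2-en-1-yl)-1,3-dioxolan-4-yl]ethan-1-ol
Conditions: Me2C(OMe)2, PPTS (cat.), acetone, rt
Reagents that add atoms: 2,2-dimethoxypropane, COC(C)(C)OC
Why: Thermodynamic acetonide formation selects the 1,2-diol (five-membered dioxolane) and leaves the C15 hydroxyl free.

Step 12
Reactants: 22 acetonide alcohol
Product: 23 tert-butyl{2-[(4S)-2,2-dimethyl-4-(prop-2-en-1-yl)-1,3-dioxolan-4-yl]ethoxy}diphenylsilane
Conditions: TBDPSCl, imidazole, CH2Cl2, rt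
Reagents that add atoms: tert-butyldiphenylsilyl chloride, CC(C)(C)[Si](Cl)(c1ccccc1)c1ccccc1
Why: Silylation of the primary alcohol with a group that survives the later acidic steps.

Step 13
Reactants: 23 silyl ether
Product: 25 2-[(4S)-4-(2-{[tert-butyl(diphenyl)silyl]oxy}ethyl)-2,2-dimethyl-1,3-dioxolan-4-yl]ethan-1-ol, via aldehyde 24 (not isolated)
Conditions: O3, CH2Cl2/MeOH, −78 °C; then NaBH4, −78 °C to rt
Reagents that add atoms: ozone, [O-][O+]=O
Why: Ozonolysis of the terminal alkene with reductive work-up shortens the allyl group to the C12–C11 hydroxyethyl arm.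

Step 14
Reactants: 25 primary alcohol
Product: 26 tert-butyl{2-[(4R)-4-(2-iodoethyl)-2,2-dimethyl-1,3-dioxolan-4-yl]ethoxy}diphenylsilane
Conditions: I2, PPh3, imidazole, CH2Cl2, 0 °C to rt
Reagents that add atoms: iodine, II
Why: Appel-type iodination (SN2) of the primary alcohol gives the organometallic precursor.

Step 15
Reactants: 26 iodide (2.8 equiv); 16 keto lactone
Product: 29 9α-hydroxy adduct (C11 β; side chain carrying the C13/C16 acetonide and C15-OTBDPS), via alkyllithium 27 (not isolated), via alkylcerium dichloride 28 (not isolated)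
Conditions: t-BuLi, Et2O/pentane, −78 °C; CeCl3, THF, −78 °C; then 16, −78 °C; aq. NH4Cl
Reagents that add atoms: none
Why: Iodine–lithium exchange and transmetalation give a weakly basic organocerium reagent that adds 1,2 to the hindered ketone from the β face (axial attack, anti to the axial 8α-CH3 and C1), setting C9 as R with O9 α; one equivalent is consumed by the free 6-OH.

Step 16
Reactants: 29 adduct
Product: 30 tetraol (6-OH; 9-OH; 13-OH; 16-OH; C15-OTBDPS)
Conditions: PPTS, MeOH, 40 °C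
Reagents that add atoms: none
Why: Acid-catalysed transketalisation removes the acetonide while the silyl ether, the lactone and the tertiary alcohols are untouched.

Step 17
Reactants: 30 tetraol
Product: 32 (13S)-13,16-epoxide, via primary tosylate 31 (not isolated)
Conditions: TsCl, Et3N, Bu2SnO (cat.), CH2Cl2, rt; then DBU, 0 °C to rt
Reagents that add atoms: none
Why: Tin-acetal-catalysed sulfonylation is selective for the primary hydroxyl of the 1,2-diol, and DBU closes the epoxide by intramolecular Williamson displacement with C13 unchanged.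

Step 18
Reactants: 32 epoxide
Product: 33 spiro tetrahydrofuran with C16H2OH (13R)
Conditions: CSA (cat.), CH2Cl2, 0 °C
Reagents that add atoms: none
Why: Acid-catalysed 5-exo-tet epoxide opening by the tertiary 9-OH at the tertiary carbon proceeds with inversion, forming the spiro tetrahydrofuran and setting C13 as R.

Step 19
Reactants: 33 primary alcohol
Product: 35 C16 carboxylic acid, via aldehyde 34 (not isolated)
Conditions: TEMPO (cat.), PhI(OAc)2, MeCN/H2O, rt
Reagents that add atoms: water, O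
Why: Oxoammonium (TEMPO) oxidation is selective for the primary alcohol over the hindered secondary 6-OH and runs through the aldehyde hydrate to the acid.

Step 20
Reactants: 35 silyl ether acid
Product: 37 CNP0393616.2, via dihydroxy acid 36 (not isolated)
Conditions: HF (48% aq.), MeCN, rt
Reagents that add atoms: none
Why: Desilylation frees the C15 alcohol, which lactonises onto the C16 acid under the acidic conditions to complete the spiro γ-lactone.

**Compound list**
1 | benzyl propanoate | CCC(=O)OCc1ccccc1 | starting material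
2 | lithium enolate of benzyl propanoate | CC=C(O[Li])OCc1ccccc1 | intermediate
3 | benzyl 5-iodo-2-methylpentanoate (racemic) | CC(CCCI)C(=O)OCc1ccccc1 | intermediate
4 | (S)-(+)-carvone | CC1=CC[C@H](C(C)=C)CC1=O | starting material
5 | lithium α′-enolate of (S)-carvone | CC1=CC[C@H](C(C)=C)C=C1O[Li] | intermediate
6 | benzyl 2-methyl-5-[(1R,6S)-3-methyl-2-oxo-6-(prop-1-en-2-yl)cyclohex-3-en-1-yl]pentanoate (trans; ester α-carbon unassigned) | CC1=CC[C@H](C(C)=C)[C@@H](CCCC(C)C(=O)OCc2ccccc2)C1=O | intermediate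
7 | lithium enolate of 6 | CC1=CC[C@H](C(C)=C)C(CCCC(C)C(=O)OCc2ccccc2)=C1O[Li] | intermediate
8 | benzyl 5-[(1S,6R)-1-(benzyloxymethyl)-3-methyl-2-oxo-6-(prop-1-en-2-yl)cyclohex-3-en-1-yl]-2-methylpentanoate | CC1=CC[C@H](C(C)=C)[C@@](CCCC(C)C(=O)OCc2ccccc2)(COCc2ccccc2)C1=O | intermediate
9 | α-methoxy hydroperoxide from ozonolysis of 8 | CC1=CC[C@H](C(C)(OC)OO)[C@@](CCCC(C)C(=O)OCc2ccccc2)(COCc2ccccc2)C1=O | intermediate
10 | benzyl 5-[(1S)-1-(benzyloxymethyl)-3-methyl-2-oxocyclohexa-3,5-dien-1-yl]-2-methylpentanoate | CC1=CC=C[C@@](CCCC(C)C(=O)OCc2ccccc2)(COCc2ccccc2)C1=O | intermediate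
11 | potassium ester enolate of 10 | CC1=CC=C[C@@](CCCC(C)=C(O[K])OCc2ccccc2)(COCc2ccccc2)C1=O | intermediate
12 | potassium dienolate of the ring-closed cis-fused bicycle | [K]OC1=C(C)C=C[C@H]2[C@]1(COCc1ccccc1)CCC[C@]2(C)C(=O)OCc1ccccc1 | intermediate
13 | cis-fused TBS dienol ether (9-OTBS; 5β-H; 4α-CH3; 4β-CO2Bn; 10β-CH2OBn) | CC(C)(C)[Si](C)(C)OC1=C(C)C=C[C@H]2[C@]1(COCc1ccccc1)CCC[C@]2(C)C(=O)OCc1ccccc1 | intermediate
14 | benzyl (4S,5S,6R,10S)-6β-hydroxy-9-oxo-7-ene ester with 10β-CH2OBn | CC1=C[C@@H](O)[C@H]2[C@](COCc3ccccc3)(CCC[C@]2(C)C(=O)OCc2ccccc2)C1=O | intermediate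
15 | (4S,5S,6R,8R,10S)-6,20-dihydroxy-9-oxo acid | C[C@@H]1C[C@@H](O)[C@H]2[C@](CO)(CCC[C@]2(C)C(O)=O)C1=O | intermediate
16 | (4S,5S,6R,8R,10S)-6β-hydroxy-8α-methyl-9-oxo cis-decalin 19,20-lactone | C[C@@H]1C[C@@H](O)[C@H]2[C@]3(CCC[C@]2(C)C(=O)OC3)C1=O | intermediate
17 | (S)-malic acid | O[C@@H](CC(O)=O)C(O)=O | starting material
18 | [(2S,4S)-2-tert-butyl-5-oxo-1,3-dioxolan-4-yl]acetic acid | CC(C)(C)[C@H]1O[C@@H](CC(O)=O)C(=O)O1 | intermediate
19 | dilithium dianion of 18 | CC(C)(C)[C@H]1OC(CC(=O)O[Li])=C(O[Li])O1 | intermediate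
20 | [(2S,4S)-2-tert-butyl-5-oxo-4-(prop-2-en-1-yl)-1,3-dioxolan-4-yl]acetic acid | CC(C)(C)[C@H]1O[C@@](CC=C)(CC(O)=O)C(=O)O1 | intermediate
21 | (3S)-3-(hydroxymethyl)hex-5-ene-1,3-diol | OC[C@](O)(CC=C)CCO | intermediate
22 | 2-[(4S)-2,2-dimethyl-4-(prop-2-en-1-yl)-1,3-dioxolan-4-yl]ethan-1-ol | CC1(C)OC[C@](CC=C)(CCO)O1 | intermediate
23 | tert-butyl{2-[(4S)-2,2-dimethyl-4-(prop-2-en-1-yl)-1,3-dioxolan-4-yl]ethoxy}diphenylsilane | CC1(C)OC[C@](CC=C)(CCO[Si](c2ccccc2)(c2ccccc2)C(C)(C)C)O1 | intermediate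
24 | 2-[(4R)-4-(2-{[tert-butyl(diphenyl)silyl]oxy}ethyl)-2,2-dimethyl-1,3-dioxolan-4-yl]acetaldehyde | CC1(C)OC[C@](CC=O)(CCO[Si](c2ccccc2)(c2ccccc2)C(C)(C)C)O1 | intermediate
25 | 2-[(4S)-4-(2-{[tert-butyl(diphenyl)silyl]oxy}ethyl)-2,2-dimethyl-1,3-dioxolan-4-yl]ethan-1-ol | CC1(C)OC[C@](CCO)(CCO[Si](c2ccccc2)(c2ccccc2)C(C)(C)C)O1 | intermediate
26 | tert-butyl{2-[(4R)-4-(2-iodoethyl)-2,2-dimethyl-1,3-dioxolan-4-yl]ethoxy}diphenylsilane | CC1(C)OC[C@](CCI)(CCO[Si](c2ccccc2)(c2ccccc2)C(C)(C)C)O1 | intermediate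
27 | alkyllithium from 26 | CC1(C)OC[C@](CC[Li])(CCO[Si](c2ccccc2)(c2ccccc2)C(C)(C)C)O1 | intermediate
28 | alkylcerium dichloride from 27 | CC1(C)OC[C@](CC[Ce](Cl)Cl)(CCO[Si](c2ccccc2)(c2ccccc2)C(C)(C)C)O1 | intermediate
29 | 9α-hydroxy adduct (C11 β; C13/C16 acetonide; C15-OTBDPS) | C[C@@H]1C[C@@H](O)[C@H]2[C@]3(CCC[C@]2(C)C(=O)OC3)[C@@]1(O)CC[C@]1(CCO[Si](c2ccccc2)(c2ccccc2)C(C)(C)C)COC(C)(C)O1 | intermediate
30 | 6,9,13,16-tetraol (13S; C15-OTBDPS) | C[C@@H]1C[C@@H](O)[C@H]2[C@]3(CCC[C@]2(C)C(=O)OC3)[C@@]1(O)CC[C@@](O)(CO)CCO[Si](c1ccccc1)(c1ccccc1)C(C)(C)C | intermediate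
31 | C16 primary tosylate of 30 | C[C@@H]1C[C@@H](O)[C@H]2[C@]3(CCC[C@]2(C)C(=O)OC3)[C@@]1(O)CC[C@@](O)(COS(=O)(=O)c1ccc(C)cc1)CCO[Si](c1ccccc1)(c1ccccc1)C(C)(C)C | intermediate
32 | (13S)-13,16-epoxide with free 9α-OH | C[C@@H]1C[C@@H](O)[C@H]2[C@]3(CCC[C@]2(C)C(=O)OC3)[C@@]1(O)CC[C@]1(CCO[Si](c2ccccc2)(c2ccccc2)C(C)(C)C)CO1 | intermediate
33 | (13R)-9,13-epoxy (spiro tetrahydrofuran) 16-alcohol | C[C@@H]1C[C@@H](O)[C@H]2[C@]3(CCC[C@]2(C)C(=O)OC3)[C@@]12CC[C@](CO)(CCO[Si](c1ccccc1)(c1ccccc1)C(C)(C)C)O2 | intermediate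
34 | C16 aldehyde of 33 | C[C@@H]1C[C@@H](O)[C@H]2[C@]3(CCC[C@]2(C)C(=O)OC3)[C@@]12CC[C@](C=O)(CCO[Si](c1ccccc1)(c1ccccc1)C(C)(C)C)O2 | intermediate
35 | C16 carboxylic acid (C15-OTBDPS) | C[C@@H]1C[C@@H](O)[C@H]2[C@]3(CCC[C@]2(C)C(=O)OC3)[C@@]12CC[C@](C(O)=O)(CCO[Si](c1ccccc1)(c1ccccc1)C(C)(C)C)O2 | intermediate
36 | 15-hydroxy-16-oic acid | C[C@@H]1C[C@@H](O)[C@H]2[C@]3(CCC[C@]2(C)C(=O)OC3)[C@@]12CC[C@](C(O)=O)(CCO)O2 | intermediate
37 | CNP0393616.2: (4S,5S,6R,8R,9R,10S,13R)-9,13-epoxy-6-hydroxylabdane-19,20:16,15-diolide | C[C@@H]1C[C@@H](O)[C@H]2[C@]3(CCC[C@]2(C)C(=O)OC3)[C@@]12CC[C@]1(CCOC1=O)O2 | target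

**Totals and risks**
Total step count: 20. Longest linear sequence: 13 steps (1 → 3 → 6 → 8 → 10 → 13 → 14 → 16 → 29 → 30 → 32 → 33 → 35 → 37; the malic acid branch 17 → 26 → 37 is also 13), which is 0.65 of the total.

Steps most likely to fail:

Step 5 (1,6-Michael closure: efficiency and the C4 configuration, which rests on a transition-state argument). The fallback sets out from 4 and comes back at 16, and closes ring A on a preformed lactone so that the bridge itself fixes C4. Carvone 4 is alkylated (LiN(i-Pr)2; 1-chloro-3-iodopropane) to the 6-(3-chloropropyl) ketone F1 and then hydroxymethylated (LiN(i-Pr)2; monomeric CH2O, anti to isopropenyl) to the hydroxymethyl ketone F2. Hydroboration of the isopropenyl group (9-BBN; NaBO3·4H2O) gives the diol F3, and TEMPO/PhI(OAc)2 oxidative lactonisation (the less hindered C19 alcohol is oxidised first) gives the trans-fused chloro lactone F4. Halide exchange with NaI gives the iodo lactone F5. LiN(i-Pr)2 (2.2 equiv) then forms the ring B dienolate and the lactone enolate, and the latter alkylates intramolecularly to the bridged enone lactone F6. TBSOTf/Et3N gives the silyl dienol ether F7, DMDO gives the 6β-hydroxy enone lactone F8, and hydrogenation (H2, Pd/C) from the β face gives 16.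

Step 6 (γ- versus α-attack of the oxidant, and the C6 face). The fallback sets out from 13 and comes back at 14, replacing the direct oxidation by an epoxide/E1cB sequence. Kinetic α-protonation of 13 (AcOH, THF, −78 °C) gives the deconjugated β,γ-unsaturated ketone F9; mCPBA epoxidises the isolated C6=C7 bond from the convex β face to the 6β,7β-epoxy ketone F10; DBU opens the epoxide by E1cB elimination to give 14.

Step 15 (addition of a primary alkylcerium to a ketone flanked by a quaternary and an epimerisable tertiary carbon). The fallback sets out from 14 and comes back at 33, adding the side chain before C7=C8 is reduced. BCl3 (CH2Cl2, −78 °C) removes both benzyl groups from 14 and the hydroxy acid lactonises to the 6β-hydroxy enone lactone F8. Reagent 28 adds 1,2 to the enone carbonyl from the β face, with no α-stereocentre at risk, to give the tertiary allylic alcohol F11. Methanolysis (PPTS, MeOH) gives the tetraol F12; TsCl/Et3N/Bu2SnO gives the primary tosylate F13; DBU gives the epoxide F14; CSA gives the spiro tetrahydrofuran alkene F15. Hydrogenation with [Ir(cod)(PCy3)(py)]PF6, directed by the allylic 6β-hydroxyl to the β face, then gives 33.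

Further compounds
F1 | step 5 | (5S,6R)-6-(3-chloropropyl)-2-methyl-5-(prop-1-en-2-yl)cyclohex-2-en-1-one | CC1=CC[C@H](C(C)=C)[C@@H](CCCCl)C1=O
F2 | step 5 | (5R,6S)-6-(3-chloropropyl)-6-(hydroxymethyl)-2-methyl-5-(prop-1-en-2-yl)cyclohex-2-en-1-one | CC1=CC[C@H](C(C)=C)[C@@](CCCCl)(CO)C1=O
F3 | step 5 | diol from hydroboration of F2 (C19-OH and C20-OH; C4 unassigned) | CC1=CC[C@H](C(C)CO)[C@@](CCCCl)(CO)C1=O
F4 | step 5 | trans-fused 19,20-lactone with 3-chloropropyl chain on C10 (C4 unassigned) | CC1=CC[C@H]2[C@@](CCCCl)(COC(=O)C2C)C1=O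
F5 | step 5 | trans-fused 19,20-lactone with 3-iodopropyl chain on C10 | CC1=CC[C@H]2[C@@](CCCI)(COC(=O)C2C)C1=O
F6 | step 5 | (4S,5S,10S)-9-oxo-7-ene bridged 19,20-lactone (no 6-OH) | CC1=CC[C@H]2[C@]3(CCC[C@]2(C)C(=O)OC3)C1=O
F7 | step 5 | TBS dienol ether of F6 | CC(C)(C)[Si](C)(C)OC1=C(C)C=C[C@H]2[C@]13CCC[C@]2(C)C(=O)OC3
F8 | step 5 | (4S,5S,6R,10S)-6β-hydroxy-9-oxo-7-ene 19,20-lactone | CC1=C[C@@H](O)[C@H]2[C@]3(CCC[C@]2(C)C(=O)OC3)C1=O
F9 | step 6 | deconjugated 9-oxo-6-ene benzyl ester (C8 unassigned) | CC1C=C[C@H]2[C@](COCc3ccccc3)(CCC[C@]2(C)C(=O)OCc2ccccc2)C1=O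
F10 | step 6 | 6β,7β-epoxy-9-oxo benzyl ester | CC1[C@H]3O[C@H]3[C@H]2[C@](COCc3ccccc3)(CCC[C@]2(C)C(=O)OCc2ccccc2)C1=O
F11 | step 15 | 7-ene 9α-hydroxy adduct with acetonide side chain | CC1=C[C@@H](O)[C@H]2[C@]3(CCC[C@]2(C)C(=O)OC3)[C@@]1(O)CC[C@]1(CCO[Si](c2ccccc2)(c2ccccc2)C(C)(C)C)COC(C)(C)O1
F12 | step 15 | 7-ene 6,9,13,16-tetraol | CC1=C[C@@H](O)[C@H]2[C@]3(CCC[C@]2(C)C(=O)OC3)[C@@]1(O)CC[C@@](O)(CO)CCO[Si](c1ccccc1)(c1ccccc1)C(C)(C)C
F13 | step 15 | 7-ene C16 primary tosylate | CC1=C[C@@H](O)[C@H]2[C@]3(CCC[C@]2(C)C(=O)OC3)[C@@]1(O)CC[C@@](O)(COS(=O)(=O)c1ccc(C)cc1)CCO[Si](c1ccccc1)(c1ccccc1)C(C)(C)C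
F14 | step 15 | 7-ene (13S)-13,16-epoxide | CC1=C[C@@H](O)[C@H]2[C@]3(CCC[C@]2(C)C(=O)OC3)[C@@]1(O)CC[C@]1(CCO[Si](c2ccccc2)(c2ccccc2)C(C)(C)C)CO1
F15 | step 15 | 7-ene (13R)-9,13-epoxy 16-alcohol | CC1=C[C@@H](O)[C@H]2[C@]3(CCC[C@]2(C)C(=O)OC3)[C@@]12CC[C@](CO)(CCO[Si](c1ccccc1)(c1ccccc1)C(C)(C)C)O2
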